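## Retrosynthetic overview

1. Azafrin ⇒ ester hydrolysis of its methyl ester ⇒ Wittig disconnection at C11=C12 into a C15 diol phosphonium salt and a C12 aldehyde ester.
2. C12 aldehyde ester ⇒ mono-Wittig of the technical C10 dialdehyde with Ph3P=CHCO2Me.
3. C15 phosphonium salt ⇒ tertiary vinyl carbinol (SN1' with PPh3·HBr) ⇒ vinyl Grignard addition to (5R,6R)-5,6-dihydroxy-5,6-dihydro-β-ionone.
4. Diol ketone ⇒ β-ionone by one catalytic enantioselective anti-dihydroxylation (C6–O from a chiral dioxirane, C5–O from water with inversion). This step alone sets both stereocentres.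
5. Rings: none is built. The cyclohexane ring is that of β-ionone; the only ring formed is the transient oxirane, closed and opened within the first step.

Assumption: carotenoid numbering is used (ring C1–C6, chain C7–C15, then C15'–C10'), and the C10 dialdehyde and the fructose-derived ketone catalyst are taken as purchasable.

## Route

Step 1
Reactants: 1 β-ionone [(3E)-4-(2,6,6-trimethylcyclohex-1-en-1-yl)but-3-en-2-one]
Product: 3 (3E)-4-[(1R,2R)-1,2-dihydroxy-2,6,6-trimethylcyclohexyl]but-3-en-2-one, via (5S,6R)-5,6-epoxy-5,6-dihydro-β-ionone 2 (not isolated)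
Conditions: fructose-derived 1,2:4,5-di-O-isopropylidene Shi ketone (30 mol %, the enantiomer that delivers the drawn configuration of 2), KHSO5 (as 2KHSO5·KHSO4·K2SO4), K2CO3, Bu4NHSO4, MeCN/aq. Na2B4O7 (pH 10.5), 0 °C; then crude 2, 0.5 M aq. HClO4/THF, 0 to 23 °C
Reagents that add atoms: potassium peroxymonosulfate, [K+].[O-]S(=O)(=O)OO (oxygen on C6); water, O (oxygen on C5)
Why: Proposed new method: a telescoped catalytic enantioselective anti-dihydroxylation of the tetrasubstituted γ,δ-alkene of a dienone, a substrate class on which it has not been shown. The chiral dioxirane from the Shi ketone and KHSO5 is electrophilic and attacks only the electron-rich C5=C6 bond (the enone C7=C8 is inert) through the spiro transition state, with the C5 methyl in the crowded quadrant normally taken by the olefinic hydrogen of a trisubstituted alkene and the enone arm where phenyl sits in 1-phenylcyclohexene; the appropriate enantiomer of the ketone should give the (5S,6R)-oxirane 2. Aqueous acid then opens 2 by backside attack of water at C5 (tertiary and not deactivated by the enone, unlike the neopentyl, enone-conjugated C6), inverting C5 and keeping the C6–O bond, which gives the (5R,6R)-trans-diol; its enantiopurity is polished by crystallisation or chiral chromatography if needed. Closest known reactions: Shi asymmetric epoxidation of trisubstituted alkenes and of the distal alkene of conjugated dienoates, and acid-catalysed trans-hydrolysis of substituted cyclohexene oxides.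

Step 2
Reactants: 3 (3E)-4-[(1R,2R)-1,2-dihydroxy-2,6,6-trimethylcyclohexyl]but-3-en-2-one
Product: 4 (1R,2R)-1-[(1E)-3-hydroxy-3-methylpenta-1,4-dien-1-yl]-2,6,6-trimethylcyclohexane-1,2-diol (both epimers at the new carbinol carbon C9)
Conditions: CH2=CHMgBr (3.5 equiv), THF, −20 to 0 °C; then H2O
Reagents that add atoms: vinylmagnesium bromide, C=C[Mg]Br
Why: Grignard 1,2-addition: two equivalents of CH2=CHMgBr are spent on the two hydroxyl groups and the third adds to the ketone carbonyl in the 1,2-sense as in the technical vinylation of β-ionone, giving the C9 carbinol as both epimers, which is harmless because C9 becomes sp2 in step 3, while C5 and C6 are untouched.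

Step 3
Reactants: 4 (1R,2R)-1-[(1E)-3-hydroxy-3-methylpenta-1,4-dien-1-yl]-2,6,6-trimethylcyclohexane-1,2-diol
Product: 5 [(2E,4E)-5-[(1R,2R)-1,2-dihydroxy-2,6,6-trimethylcyclohexyl]-3-methylpenta-2,4-dien-1-yl]triphenylphosphonium bromide
Conditions: PPh3·HBr (1.05 equiv), MeOH, 0 to 23 °C; crystallise (acetone/EtOAc)
Reagents that add atoms: triphenylphosphine hydrobromide, Br.P(c1ccccc1)(c1ccccc1)c1ccccc1
Why: SN1' phosphonium-salt formation with allylic transposition (the technical vinyl-ionol to C15 Wittig salt reaction): the doubly allylic tertiary C9 alcohol is by far the most easily ionised hydroxyl, and PPh3 traps the pentadienyl cation at its unhindered terminus C11 to give the conjugated salt, whose 9E isomer is obtained pure by crystallisation; no stereocentre is formed or lost.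

Step 4
Reactants: 6 (2E,4E,6E)-2,7-dimethylocta-2,4,6-trienedial
Product: 7 methyl (2E,4E,6E,8E)-4,9-dimethyl-10-oxodeca-2,4,6,8-tetraenoate
Conditions: Ph3P=CHCO2Me (0.85 equiv), CH2Cl2, 0 to 23 °C
Reagents that add atoms: methyl (triphenylphosphoranylidene)acetate, COC(=O)C=P(c1ccccc1)(c1ccccc1)c1ccccc1
Why: Wittig olefination with a stabilised ylide gives the new C11'=C12' bond E, and with the dialdehyde in excess mono-olefination prevails because the remaining formyl group of 7 is a longer vinylogue and less electrophilic; 7 is separated from recovered 6 and a little diester by chromatography.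

Step 5
Reactants: 5 [(2E,4E)-5-[(1R,2R)-1,2-dihydroxy-2,6,6-trimethylcyclohexyl]-3-methylpenta-2,4-dien-1-yl]triphenylphosphonium bromide (1.1 equiv); 7 methyl (2E,4E,6E,8E)-4,9-dimethyl-10-oxodeca-2,4,6,8-tetraenoate
Product: 10 azafrin [(2E,4E,6E,8E,10E,12E,14E)-15-[(1R,2R)-1,2-dihydroxy-2,6,6-trimethylcyclohexyl]-4,9,13-trimethylpentadeca-2,4,6,8,10,12,14-heptaenoic acid], via C15 phosphonium ylide 8 (not isolated), via methyl azafrinate 9 (not isolated)
Conditions: NaOMe (1.2 equiv), MeOH/CH2Cl2, 0 to 23 °C; then aq. KOH, 60 °C, N2, dark; wash (toluene); then AcOH to pH 5, 0 °C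
Reagents that add atoms: potassium hydroxide, [K+].[OH-]
Why: Wittig olefination of the semi-stabilised allylic ylide 8 with polyenal 7 (the classical C15 + Cn carotenoid coupling) forms C11=C12 as an E/Z mixture; the warm alkaline phase then saponifies the methyl ester (BAc2) and thermally converts the sterically hindered 11Z isomer into the all-E form, Ph3PO is washed out of the aqueous carboxylate, and AcOH, too weak to ionise the tertiary allylic C6 alcohol, releases all-E 10 with C5 and C6 unchanged.

## Compound list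

1 | β-ionone, (3E)-4-(2,6,6-trimethylcyclohex-1-en-1-yl)but-3-en-2-one | CC(=O)/C=C/C1=C(C)CCCC1(C)C | starting material
2 | (5S,6R)-5,6-epoxy-5,6-dihydro-β-ionone, (3E)-4-[(1R,6S)-2,2,6-trimethyl-7-oxabicyclo[4.1.0]heptan-1-yl]but-3-en-2-one | CC(=O)/C=C/[C@]12O[C@@]1(C)CCCC2(C)C | intermediate (not isolated)
3 | (5R,6R)-5,6-dihydroxy-5,6-dihydro-β-ionone, (3E)-4-[(1R,2R)-1,2-dihydroxy-2,6,6-trimethylcyclohexyl]but-3-en-2-one | CC(=O)/C=C/[C@@]1(O)C(C)(C)CCC[C@@]1(C)O | intermediate
4 | (1R,2R)-1-[(1E)-3-hydroxy-3-methylpenta-1,4-dien-1-yl]-2,6,6-trimethylcyclohexane-1,2-diol (C9 epimer mixture) | C=CC(C)(O)/C=C/[C@@]1(O)C(C)(C)CCC[C@@]1(C)O | intermediate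
5 | [(2E,4E)-5-[(1R,2R)-1,2-dihydroxy-2,6,6-trimethylcyclohexyl]-3-methylpenta-2,4-dien-1-yl]triphenylphosphonium bromide | C/C(=C\C[P+](c1ccccc1)(c1ccccc1)c1ccccc1)/C=C/[C@@]1(O)C(C)(C)CCC[C@@]1(C)O.[Br-] | intermediate
6 | (2E,4E,6E)-2,7-dimethylocta-2,4,6-trienedial (C10 dialdehyde) | O=C/C(C)=C/C=C/C=C(\C)C=O | starting material
7 | methyl (2E,4E,6E,8E)-4,9-dimethyl-10-oxodeca-2,4,6,8-tetraenoate | COC(=O)/C=C/C(C)=C/C=C/C=C(\C)C=O | intermediate
8 | C15 phosphonium ylide, (1R,2R)-1-[(1E,3E)-3-methyl-5-(triphenyl-λ5-phosphanylidene)penta-1,3-dien-1-yl]-2,6,6-trimethylcyclohexane-1,2-diol | C/C(=C\C=P(c1ccccc1)(c1ccccc1)c1ccccc1)/C=C/[C@@]1(O)C(C)(C)CCC[C@@]1(C)O | intermediate (not isolated)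
9 | methyl azafrinate, methyl (2E,4E,6E,8E,10E,12E,14E)-15-[(1R,2R)-1,2-dihydroxy-2,6,6-trimethylcyclohexyl]-4,9,13-trimethylpentadeca-2,4,6,8,10,12,14-heptaenoate (formed as an 11E/11Z mixture, drawn all-E) | CC(/C=C/C=C(C)/C=C/[C@@]1(O)C(C)(C)CCC[C@@]1(C)O)=C\C=C\C=C(C)\C=C\C(=O)OC | intermediate (not isolated)
10 | azafrin, (2E,4E,6E,8E,10E,12E,14E)-15-[(1R,2R)-1,2-dihydroxy-2,6,6-trimethylcyclohexyl]-4,9,13-trimethylpentadeca-2,4,6,8,10,12,14-heptaenoic acid | CC(/C=C/C=C(C)/C=C/[C@@]1(O)C(C)(C)CCC[C@@]1(C)O)=C\C=C\C=C(C)\C=C\C(=O)O | target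

## Step count and risks

Total steps: 5. Longest linear sequence: 4 (steps 1, 2, 3, 5).

**Step 1 (proposed new method).** Risks: modest enantioselectivity on a tetrasubstituted alkene, and elimination of 2 to 6-hydroxy-α-ionone instead of hydration. One calibration run settles the choice of ketone enantiomer. The fallback uses known chemistry, sets out from 1 and comes back at 3. Compound 1 is epoxidised with 3-chloroperoxybenzoic acid (CH2Cl2, 0 °C; only the 5,6-alkene reacts) to the racemic oxirane, that is 2 together with its enantiomer (5R,6S)-5,6-epoxy-5,6-dihydro-β-ionone F1. Hydrolysis with dilute aq. HClO4 in THF gives the racemic trans-diol, that is 3 together with its enantiomer (3E)-4-[(1S,2S)-1,2-dihydroxy-2,6,6-trimethylcyclohexyl]but-3-en-2-one F2. Preparative chiral SFC on an amylose tris(3,5-dimethylphenylcarbamate) phase then delivers 3.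

**Step 3.** Risk: the pentadienyl cation next to the free C6 hydroxyl may undergo a semipinacol shift or be captured by the C5 hydroxyl. The fallback avoids any carbocation, sets out from 3 (step 2 is then not needed) and comes back at 5. Horner–Wadsworth–Emmons olefination of 3 with triethyl phosphonoacetate and LiN(SiMe3)2 (excess, THF, 0 to 25 °C, lithium alkoxides kept cold to suppress retro-aldol-type ring opening) gives ethyl (2E,4E)-5-[(1R,2R)-1,2-dihydroxy-2,6,6-trimethylcyclohexyl]-3-methylpenta-2,4-dienoate F3; the 9Z isomer is removed by chromatography. Reduction with i-Bu2AlH (CH2Cl2, −78 °C) gives (1R,2R)-1-[(1E,3E)-5-hydroxy-3-methylpenta-1,3-dien-1-yl]-2,6,6-trimethylcyclohexane-1,2-diol F4. Appel bromination of the primary allylic alcohol only (CBr4, PPh3, CH2Cl2, −20 °C) gives (1R,2R)-1-[(1E,3E)-5-bromo-3-methylpenta-1,3-dien-1-yl]-2,6,6-trimethylcyclohexane-1,2-diol F5, which is quaternised by excess PPh3 in the same flask (SN2) to 5.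

**Step 5.** Risks: incomplete convergence of the E/Z mixture and difficult purification of the polyene acid from a one-flask sequence. The fallback changes the order of bond construction, sets out from 5 together with 6 (step 4 is then not needed) and comes back at 9. Ylide 8 (from 5, NaOMe, MeOH) is condensed with an excess of dialdehyde 6 to give (2E,4E,6E,8E,10E,12E)-13-[(1R,2R)-1,2-dihydroxy-2,6,6-trimethylcyclohexyl]-2,7,11-trimethyltrideca-2,4,6,8,10,12-hexaenal F6, a neutral aldehyde that is isomerised thermally and purified to the all-E form by crystallisation or chromatography. A second, E-selective Wittig reaction with Ph3P=CHCO2Me gives 9, now isolated and crystallised, which is saponified separately (KOH, aq. MeOH; AcOH) to 10.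

## Further compounds

F1 | step 1 | (5R,6S)-5,6-epoxy-5,6-dihydro-β-ionone, (3E)-4-[(1S,6R)-2,2,6-trimethyl-7-oxabicyclo[4.1.0]heptan-1-yl]but-3-en-2-one | CC(=O)/C=C/[C@@]12O[C@]1(C)CCCC2(C)C
F2 | step 1 | (3E)-4-[(1S,2S)-1,2-dihydroxy-2,6,6-trimethylcyclohexyl]but-3-en-2-one | CC(=O)/C=C/[C@]1(O)C(C)(C)CCC[C@]1(C)O
F3 | step 3 | ethyl (2E,4E)-5-[(1R,2R)-1,2-dihydroxy-2,6,6-trimethylcyclohexyl]-3-methylpenta-2,4-dienoate | CCOC(=O)/C=C(\C)/C=C/[C@@]1(O)C(C)(C)CCC[C@@]1(C)O
F4 | step 3 | (1R,2R)-1-[(1E,3E)-5-hydroxy-3-methylpenta-1,3-dien-1-yl]-2,6,6-trimethylcyclohexane-1,2-diol | OC/C=C(\C)/C=C/[C@@]1(O)C(C)(C)CCC[C@@]1(C)O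
F5 | step 3 | (1R,2R)-1-[(1E,3E)-5-bromo-3-methylpenta-1,3-dien-1-yl]-2,6,6-trimethylcyclohexane-1,2-diol | BrC/C=C(\C)/C=C/[C@@]1(O)C(C)(C)CCC[C@@]1(C)O
F6 | step 5 | (2E,4E,6E,8E,10E,12E)-13-[(1R,2R)-1,2-dihydroxy-2,6,6-trimethylcyclohexyl]-2,7,11-trimethyltrideca-2,4,6,8,10,12-hexaenal | O=C/C(C)=C/C=C/C=C(C)/C=C/C=C(C)/C=C/[C@@]1(O)C(C)(C)CCC[C@@]1(C)O
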